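The easy step was a subtraction: what had gone from the two substrates by the last reading of each run.

| flask | left-handed substrate | right-handed substrate | gas | catalyst | remark | time |
|---|---|---|---|---|---|---|
| teal | 0.022 M | 0.022 M | 2.3 mM (held) | 0.22 mM | run made earlier |  |
| grey | 0.022 M | 0.022 M | 2.3 mM (held) | 0.88 mM | run made earlier |  |
| ochre | 0.011 M | 0.011 M | 2.3 mM (held) | 0.44 mM | run made earlier |  |
| flask | 0.022 M | 0.022 M | 2.3 mM (held) | 0.44 mM |  | 8.0 min |

| run | time / min | right-handed substrate / % | left-handed substrate / % | left-handed product / % |
|---|---|---|---|---|
| teal | 0.250 | 53 | 48 | 1 |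
| teal | 0.667 | 49 | 47 | 4 |
| teal | 1.33 | 49 | 42 | 9 |
| teal | 2.00 | 40 | 38 | 15 |
| teal | 3.00 | 37 | 32 | 22 |
| teal | 4.00 | 34 | 28 | 26 |
| teal | 5.00 | 30 | 25 | 35 |
| grey | 0.417 | 52 | 45 | 3 |
| grey | 0.667 | 48 | 42 | 6 |
| grey | 0.833 | 41 | 43 | 8 |
| grey | 1.33 | 44 | 45 | 9 |
| grey | 2.00 | 41 | 38 | 15 |
| grey | 3.00 | 37 | 30 | 25 |
| grey | 5.00 | 24 | 18 | 38 |
| ochre | 1.00 | 44 | 38 | 14 |
| ochre | 2.00 | 37 | 25 | 28 |
| ochre | 3.00 | 26 | 12 | 43 |
| ochre | 4.00 | 20 | 12 | 43 |
| ochre | 5.00 | 9 | 1 | 60 |

(readings scatter by 2 percentage points)

- catalyst is single-handed; left-handed substrate and right-handed substrate are mirror images of each other, charged as a racemate, each of them at the stated concentration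
- at the start none of partner is dissolved
- the numbers in the tables scatter by 2 percentage points (one standard deviation)
- steps thought possible: partner + catalyst + left-handed substrate -> catalyst + left-handed product; gas <-> partner; partner + catalyst + right-handed substrate -> catalyst + right-handed product; partner -> decomposed reagent; left-handed substrate <-> right-handed substrate

1. whether the excess of right-handed substrate over left-handed substrate among what is left of the two reaches 95% by 8.0 min (yes / no)
2. the highest excess of right-handed substrate over left-handed substrate among what is left of the two up to 8.0 min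

Divided by time, that loss was 3.96 mM min⁻¹ in the teal run and 5.10 mM min⁻¹ in the grey run, so 4.00 times the catalyst gave 1.29 times the drain, far less than in proportion. I therefore took partner as quasi-steady, with the crossing from gas as the rate-limiting step. From the mean drain of the three runs, 4.34 mM min⁻¹, I reckoned 9.27 mM of the two substrates in the flask at 8.0 min.

In the ochre run, the drop in left-handed substrate, read as 49.0%, was smaller than the 60% of left-handed product read, so substrate had crossed over. The second amount was therefore 2.20 mM, read as the mean at the last readings: the held gap, c(right-handed substrate) minus c(left-handed substrate) once racemisation closes it as fast as selective burning opens it.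

The excess is the ratio of these two amounts, and it climbs while the gap holds and the substrates shrink. I therefore put the top at 8.0 min, at 23.7%, lower than 95%, and answered no.

The forecast answered no, with a top of 35%, holding that “the supply of partner from the gas limits the rate”.

The flask gave no, with a top of 27.9%.

    partner + catalyst + left-handed substrate → catalyst + left-handed product (k = 69000 L² mol⁻² s⁻¹)
    gas ⇌ partner, rate k2*(csat - [partner]) (kL = 0.0360 s⁻¹)
    partner + catalyst + right-handed substrate → catalyst + right-handed product (k = 27000 L² mol⁻² s⁻¹)
    partner → decomposed reagent (k = 0.00730 s⁻¹)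
    left-handed substrate ⇌ right-handed substrate (k = 0.00400 s⁻¹)

At 8.00 min the flask's gap stood at 2.32 mM against the held gap of 2.20 mM, over 8.33 mM of substrates against my 9.27 mM. At 3.88 min left-handed substrate was burned 1.1 times as fast as it crossed to right-handed substrate, forward step alone. Over the whole flask, the backward crossing came to 121% of the forward one. For the same flask read at 2.0 min, I reckon 2.20 mM over 35.3 mM, or 6.23%, and its simulated top was 6.96%.

The numbers in the tables were generated by integration for an exercise; noise was put on by code.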